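Everything rests on not arylating the oxygen on C4 of ring F, which is flanked by oxygenated C3 and C5; ring G is grown on it instead. Ring G has its ether on C1, hydrogens on C2 and C6 and oxygens on C3, C4 and C5, so the C3 oxygen lies meta to the ether, the pattern a cyclobutenone–ynol ether benzannulation delivers. Heating 4-(benzyloxy)-2,6-dimethoxyphenyl ethynyl ether with 3-ethoxy-4-methoxycyclobutenone should give ring G and the F–G ether in one operation. The other five ethers come from aldehyde-activated aryl halides; each aldehyde later becomes a ring hydroxyl by Baeyer–Villiger oxidation, and BBr3 finally frees all eighteen hydroxyls.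

Key step: step 6

Remark: the target has no stereocentre; rings are lettered A (2,4,6-trihydroxyphenyl end) to G (3,4,5-trihydroxyphenyl end) and each is numbered from the carbon carrying the ether oxygen toward ring A (ring A from its own ether carbon), which puts the second ether oxygen on C4 of rings B and F, C6 of rings C and E and C5 of ring D.

Step 1
Reactants: 1 4-hydroxy-2,6-dimethoxybenzaldehyde
Product: 2 4-(benzyloxy)-2,6-dimethoxybenzaldehyde
Conditions: BnBr, K2CO3, DMF, rt
Reagents that add atoms: benzyl bromide, BrCc1ccccc1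
Why: Williamson etherification of the only phenol in 1, whose para-formyl phenoxide is unhindered and has no competing nucleophilic site.

Step 2
Reactants: 2 4-(benzyloxy)-2,6-dimethoxybenzaldehyde
Product: 4 4-(benzyloxy)-2,6-dimethoxyphenol, via formate ester 3 (not isolated)
Conditions: mCPBA, CH2Cl2, 0 °C to rt; then K2CO3 (cat.), MeOH, rt
Reagents that add atoms: mCPBA, OOC(=O)c1cccc(Cl)c1
Why: Baeyer–Villiger oxidation in which the electron-rich trioxygenated aryl group migrates in preference to hydrogen, so that methanolysis of formate 3 should place the free hydroxyl unambiguously between the two methoxy groups.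

Step 3
Reactants: 4 4-(benzyloxy)-2,6-dimethoxyphenol; 5 trichloroethylene
Product: 7 5-(benzyloxy)-2-[(E)-1,2-dichloroethenyloxy]-1,3-dimethoxybenzene, via dichloroacetylene 6 (not isolated)
Conditions: K2CO3, DMF, 70 °C, argon
Reagents that add atoms: none
Why: Base-induced loss of HCl from 5 gives dichloroacetylene 6, to which the phenoxide adds with anti protonation (the trichloroethylene route to 1,2-dichlorovinyl ethers); the small linear electrophile is indifferent to the two ortho methoxy groups.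

Step 4
Reactants: 7 5-(benzyloxy)-2-[(E)-1,2-dichloroethenyloxy]-1,3-dimethoxybenzene
Product: 10 4-(benzyloxy)-2,6-dimethoxyphenyl ethynyl ether, via chloroethynyl ether 8 (not isolated), via lithium acetylide 9 (not isolated)
Conditions: n-BuLi (2.5 equiv), THF, −78 °C to −40 °C; then H2O, −78 °C
Reagents that add atoms: none
Why: Deprotonation and loss of LiCl give chloroalkyne 8, chlorine–lithium exchange gives acetylide 9 and protonation gives the terminal ynol ether (dichlorovinyl ether to alkynyl ether elimination), the benzyl ether and ring hydrogens not being metalated at −78 °C.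

Step 5
Reactants: 11 methoxyacetyl chloride; 12 ethoxyacetylene
Product: 14 racemic 3-ethoxy-4-methoxycyclobut-2-en-1-one, via methoxyketene 13 (not isolated)
Conditions: Et3N, Et2O, 0 °C to rt, slow addition of 11
Reagents that add atoms: none
Why: Dehydrochlorination gives methoxyketene 13, whose carbonyl carbon is attacked by the CH terminus of ethoxyacetylene in a ketene–alkyne (2+2) cycloaddition that puts ethoxy on C3 and methoxy on C4; C4 forms racemic without control and becomes an aromatic carbon in step 6.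

Step 6
Reactants: 10 4-(benzyloxy)-2,6-dimethoxyphenyl ethynyl ether; 14 racemic 3-ethoxy-4-methoxycyclobut-2-en-1-one
Product: 19 5-[4-(benzyloxy)-2,6-dimethoxyphenoxy]-3-ethoxy-2-methoxyphenol, via vinylketene 15 (not isolated), via vinylcyclobutenone 16 (not isolated), via dienylketene 17 (not isolated), via cyclohexadienone 18 (not isolated)
Conditions: 14 (1.2 equiv), toluene, 90 °C, argon
Reagents that add atoms: none
Why: Heat opens 14 by 4π electrocyclic ring opening (methoxy turning outward) to vinylketene 15, whose carbonyl carbon is attacked by the nucleophilic CH terminus of ynol ether 10 in a (2+2) cycloaddition to give 16; a second 4π opening gives dienylketene 17, 6π electrocyclisation gives dienone 18 and enolisation gives phenol 19. The closest known reaction type is the Danheiser benzannulation of cyclobutenones with alkoxyacetylenes. Ring G is closed by a thermal 6π electrocyclisation (six-membered, re-forming the C3–C4 bond) after the intermolecular (2+2) step has made the C2–C3 and C1–C6 bonds. No stereocentre remains, since the racemic sp3 carbons of 14, 16 and 18 all become aromatic carbons. The selectivity needed is the orientation of the (2+2) step, secured by the polarisation of the ynol ether, which puts the aryloxy carbon meta to the new hydroxyl and leaves hydrogens on C2 and C6. The aryl ynol ether has no β-hydrogen for retro-ene loss of ketene, and the benzyl and methyl ethers are inert to heating in toluene.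

Step 7
Reactants: 19 5-[4-(benzyloxy)-2,6-dimethoxyphenoxy]-3-ethoxy-2-methoxyphenol
Product: 20 5-(benzyloxy)-2-(3-ethoxy-4,5-dimethoxyphenoxy)-1,3-dimethoxybenzene
Conditions: MeI, K2CO3, DMF, rt
Reagents that add atoms: iodomethane, CI
Why: Williamson methylation of the single free phenol (ring G C3), so that the phenol unveiled next is the only nucleophile.

Step 8
Reactants: 20 5-(benzyloxy)-2-(3-ethoxy-4,5-dimethoxyphenoxy)-1,3-dimethoxybenzene
Product: 21 4-(3-ethoxy-4,5-dimethoxyphenoxy)-3,5-dimethoxyphenol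
Conditions: H2 (1 atm), Pd/C, EtOAc–MeOH, rt
Reagents that add atoms: none
Why: Hydrogenolysis of the benzyl aryl ether frees the ring F C1 hydroxyl, while diaryl ethers and alkyl aryl ethers are inert.

Step 9
Reactants: 21 4-(3-ethoxy-4,5-dimethoxyphenoxy)-3,5-dimethoxyphenol; 22 2-bromo-3,4,5-trimethoxybenzaldehyde
Product: 23 2-[4-(3-ethoxy-4,5-dimethoxyphenoxy)-3,5-dimethoxyphenoxy]-3,4,5-trimethoxybenzaldehyde
Conditions: CuI (10 mol %), picolinic acid (20 mol %), K3PO4, DMSO, 90 °C, argon
Reagents that add atoms: none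
Why: Ullmann diaryl ether coupling of an unhindered phenol with an ortho-formyl aryl bromide, a partner class in which the neighbouring carbonyl assists substitution despite two ortho substituents; it sets the ring E C6 to ring F C1 ether.

Step 10
Reactants: 23 2-[4-(3-ethoxy-4,5-dimethoxyphenoxy)-3,5-dimethoxyphenoxy]-3,4,5-trimethoxybenzaldehyde
Product: 25 2-[4-(3-ethoxy-4,5-dimethoxyphenoxy)-3,5-dimethoxyphenoxy]-3,4,5-trimethoxyphenol, via formate ester 24 (not isolated)
Conditions: mCPBA, CH2Cl2, 0 °C to rt; then K2CO3 (cat.), MeOH, rt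
Reagents that add atoms: mCPBA, OOC(=O)c1cccc(Cl)c1
Why: Baeyer–Villiger oxidation with migration of the aryl group (ortho aryloxy and para methoxy donors) and methanolysis turn the formyl-bearing carbon into the ring E C1 phenol.

Step 11
Reactants: 25 2-[4-(3-ethoxy-4,5-dimethoxyphenoxy)-3,5-dimethoxyphenoxy]-3,4,5-trimethoxyphenol; 26 4-bromo-2-fluoro-6-methoxybenzaldehyde
Product: 27 4-bromo-2-{2-[4-(3-ethoxy-4,5-dimethoxyphenoxy)-3,5-dimethoxyphenoxy]-3,4,5-trimethoxyphenoxy}-6-methoxybenzaldehyde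
Conditions: K2CO3, DMF, 80 °C
Reagents that add atoms: none
Why: Nucleophilic aromatic substitution in which the phenoxide displaces the fluoride ortho to the formyl group, far more labile than the para bromide without copper; it sets the ring E C1 to ring D C5 ether and keeps the bromide for step 17.

Step 12
Reactants: 28 2,4,6-trimethoxyphenol; 29 4-bromo-2,6-dimethoxybenzaldehyde
Product: 30 2,6-dimethoxy-4-(2,4,6-trimethoxyphenoxy)benzaldehyde
Conditions: CuI (10 mol %), picolinic acid (20 mol %), K3PO4, DMSO, 90 °C, argon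
Reagents that add atoms: none
Why: Ullmann coupling of a 2,6-disubstituted phenol with an unhindered, para-formyl-activated aryl bromide under the picolinic acid ligand system suited to hindered phenols; it sets the ring A C1 to ring B C1 ether from the hindered oxygen side.

Step 13
Reactants: 30 2,6-dimethoxy-4-(2,4,6-trimethoxyphenoxy)benzaldehyde
Product: 32 2,6-dimethoxy-4-(2,4,6-trimethoxyphenoxy)phenol, via formate ester 31 (not isolated)
Conditions: mCPBA, CH2Cl2, 0 °C to rt; then K2CO3 (cat.), MeOH, rt, argon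
Reagents that add atoms: mCPBA, OOC(=O)c1cccc(Cl)c1
Why: Baeyer–Villiger oxidation with aryl migration followed by formate methanolysis should give the ring B C4 phenol flanked by two methoxy groups.

Step 14
Reactants: 33 5-bromo-1,2,3-trimethoxybenzene
Product: 35 6-bromo-2,3,4-trimethoxybenzaldehyde, via chloro ether 34 (not isolated)
Conditions: Cl2CHOMe, TiCl4, CH2Cl2, −10 °C to 0 °C; then H2O
Reagents that add atoms: dichloromethyl methyl ether, COC(Cl)Cl; water, O
Why: Rieche formylation, in which the two open ring positions of 33 are equivalent so only one aldehyde can form, the α-chloro ether 34 being hydrolysed on aqueous work-up.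

Step 15
Reactants: 32 2,6-dimethoxy-4-(2,4,6-trimethoxyphenoxy)phenol; 35 6-bromo-2,3,4-trimethoxybenzaldehyde
Product: 36 6-[2,6-dimethoxy-4-(2,4,6-trimethoxyphenoxy)phenoxy]-2,3,4-trimethoxybenzaldehyde
Conditions: CuI (10 mol %), picolinic acid (20 mol %), K3PO4, DMSO, 90 °C, argon
Reagents that add atoms: none
Why: Ullmann coupling of a hindered phenol with an ortho-formyl aryl bromide whose other ortho position is hydrogen; it sets the ring B C4 to ring C C1 ether.

Step 16
Reactants: 36 6-[2,6-dimethoxy-4-(2,4,6-trimethoxyphenoxy)phenoxy]-2,3,4-trimethoxybenzaldehyde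
Product: 38 6-[2,6-dimethoxy-4-(2,4,6-trimethoxyphenoxy)phenoxy]-2,3,4-trimethoxyphenol, via formate ester 37 (not isolated)
Conditions: mCPBA, CH2Cl2, 0 °C to rt; then K2CO3 (cat.), MeOH, rt
Reagents that add atoms: mCPBA, OOC(=O)c1cccc(Cl)c1
Why: Baeyer–Villiger oxidation with migration of the doubly ortho-oxygenated aryl group and methanolysis should give the ring C C6 phenol.

Step 17
Reactants: 38 6-[2,6-dimethoxy-4-(2,4,6-trimethoxyphenoxy)phenoxy]-2,3,4-trimethoxyphenol; 27 4-bromo-2-{2-[4-(3-ethoxy-4,5-dimethoxyphenoxy)-3,5-dimethoxyphenoxy]-3,4,5-trimethoxyphenoxy}-6-methoxybenzaldehyde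
Product: 39 2-methoxy-4-{6-[2,6-dimethoxy-4-(2,4,6-trimethoxyphenoxy)phenoxy]-2,3,4-trimethoxyphenoxy}-6-{2-[4-(3-ethoxy-4,5-dimethoxyphenoxy)-3,5-dimethoxyphenoxy]-3,4,5-trimethoxyphenoxy}benzaldehyde
Conditions: CuI (20 mol %), picolinic acid (40 mol %), K3PO4, DMSO, 100 °C, argon
Reagents that add atoms: none
Why: Ullmann coupling joins the two halves, the hindered ring C C6 phenoxide being arylated at the unhindered bromide of 27 that the para formyl group activates; it sets the ring C C6 to ring D C1 ether.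

Step 18
Reactants: 39 protected heptamer aldehyde (formyl on ring D C4)
Product: 41 protected heptamer phenol (free hydroxyl on ring D C4; sixteen methyl ethers and one ethyl ether), via formate ester 40 (not isolated)
Conditions: mCPBA, CH2Cl2, 0 °C to rt; then K2CO3 (cat.), MeOH, rt
Reagents that add atoms: mCPBA, OOC(=O)c1cccc(Cl)c1
Why: Baeyer–Villiger oxidation of the last formyl group, flanked by methoxy and aryloxy donors, and methanolysis should install the ring D C4 oxygen.

Step 19
Reactants: 41 protected heptamer phenol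
Product: 42 CNP0130704.0
Conditions: BBr3 (40 equiv), CH2Cl2, −78 °C to rt; then H2O, 0 °C, argon
Reagents that add atoms: none
Why: Lewis-acid dealkylation of aryl alkyl ethers with BBr3 should cleave all sixteen methyl ethers and the ethyl ether while the six diaryl ethers stay intact, and hydrolysis of the aryl borates releases the eighteen hydroxyls.

Compound list
1 | 4-hydroxy-2,6-dimethoxybenzaldehyde | O=Cc1c(OC)cc(O)cc1OC | starting material
2 | 4-(benzyloxy)-2,6-dimethoxybenzaldehyde | O=Cc1c(OC)cc(OCc2ccccc2)cc1OC | intermediate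
3 | 4-(benzyloxy)-2,6-dimethoxyphenyl formate (not isolated) | O=COc1c(OC)cc(OCc2ccccc2)cc1OC | intermediate
4 | 4-(benzyloxy)-2,6-dimethoxyphenol | Oc1c(OC)cc(OCc2ccccc2)cc1OC | intermediate
5 | trichloroethylene | ClC=C(Cl)Cl | starting material
6 | dichloroacetylene (not isolated) | ClC#CCl | intermediate
7 | 5-(benzyloxy)-2-[(E)-1,2-dichloroethenyloxy]-1,3-dimethoxybenzene | Cl/C=C(/Cl)Oc1c(OC)cc(OCc2ccccc2)cc1OC | intermediate
8 | 5-(benzyloxy)-2-(chloroethynyloxy)-1,3-dimethoxybenzene (not isolated) | ClC#COc1c(OC)cc(OCc2ccccc2)cc1OC | intermediate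
9 | lithium [4-(benzyloxy)-2,6-dimethoxyphenoxy]acetylide (not isolated) | [Li]C#COc1c(OC)cc(OCc2ccccc2)cc1OC | intermediate
10 | 4-(benzyloxy)-2,6-dimethoxyphenyl ethynyl ether | C#COc1c(OC)cc(OCc2ccccc2)cc1OC | intermediate
11 | methoxyacetyl chloride | COCC(=O)Cl | starting material
12 | ethoxyacetylene | CCOC#C | starting material
13 | methoxyketene (not isolated) | COC=C=O | intermediate
14 | racemic 3-ethoxy-4-methoxycyclobut-2-en-1-one | CCOC1=CC(=O)C1OC | intermediate
15 | (3Z)-3-ethoxy-4-methoxybuta-1,3-dien-1-one (not isolated) | O=C=C/C(OCC)=C/OC | intermediate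
16 | racemic 3-[4-(benzyloxy)-2,6-dimethoxyphenoxy]-4-[(Z)-1-ethoxy-2-methoxyethenyl]cyclobut-2-en-1-one (not isolated) | O=C1C=C(Oc2c(OC)cc(OCc3ccccc3)cc2OC)C1/C(OCC)=C/OC | intermediate
17 | (3E,5Z)-3-[4-(benzyloxy)-2,6-dimethoxyphenoxy]-5-ethoxy-6-methoxyhexa-1,3,5-trien-1-one (not isolated) | O=C=C/C(Oc1c(OC)cc(OCc2ccccc2)cc1OC)=C\C(OCC)=C\OC | intermediate
18 | racemic 3-[4-(benzyloxy)-2,6-dimethoxyphenoxy]-5-ethoxy-6-methoxycyclohexa-2,4-dien-1-one (not isolated) | O=C1C=C(Oc2c(OC)cc(OCc3ccccc3)cc2OC)C=C(OCC)C1OC | intermediate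
19 | 5-[4-(benzyloxy)-2,6-dimethoxyphenoxy]-3-ethoxy-2-methoxyphenol (FG dimer; ring G hydroxyl on C3, methoxy on C4, ethoxy on C5; ring F benzyl ether) | Oc1cc(Oc2c(OC)cc(OCc3ccccc3)cc2OC)cc(OCC)c1OC | intermediate
20 | 5-(benzyloxy)-2-(3-ethoxy-4,5-dimethoxyphenoxy)-1,3-dimethoxybenzene | COc1cc(Oc2c(OC)cc(OCc3ccccc3)cc2OC)cc(OCC)c1OC | intermediate
21 | 4-(3-ethoxy-4,5-dimethoxyphenoxy)-3,5-dimethoxyphenol (FG phenol) | COc1cc(Oc2c(OC)cc(O)cc2OC)cc(OCC)c1OC | intermediate
22 | 2-bromo-3,4,5-trimethoxybenzaldehyde | O=Cc1cc(OC)c(OC)c(OC)c1Br | starting material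
23 | 2-[4-(3-ethoxy-4,5-dimethoxyphenoxy)-3,5-dimethoxyphenoxy]-3,4,5-trimethoxybenzaldehyde (EFG aldehyde) | O=Cc1cc(OC)c(OC)c(OC)c1Oc1cc(OC)c(Oc2cc(OC)c(OC)c(OCC)c2)c(OC)c1 | intermediate
24 | 2-[4-(3-ethoxy-4,5-dimethoxyphenoxy)-3,5-dimethoxyphenoxy]-3,4,5-trimethoxyphenyl formate (not isolated) | O=COc1cc(OC)c(OC)c(OC)c1Oc1cc(OC)c(Oc2cc(OC)c(OC)c(OCC)c2)c(OC)c1 | intermediate
25 | 2-[4-(3-ethoxy-4,5-dimethoxyphenoxy)-3,5-dimethoxyphenoxy]-3,4,5-trimethoxyphenol (EFG phenol) | Oc1cc(OC)c(OC)c(OC)c1Oc1cc(OC)c(Oc2cc(OC)c(OC)c(OCC)c2)c(OC)c1 | intermediate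
26 | 4-bromo-2-fluoro-6-methoxybenzaldehyde | O=Cc1c(F)cc(Br)cc1OC | starting material
27 | 4-bromo-2-{2-[4-(3-ethoxy-4,5-dimethoxyphenoxy)-3,5-dimethoxyphenoxy]-3,4,5-trimethoxyphenoxy}-6-methoxybenzaldehyde (DEFG bromo aldehyde) | O=Cc1c(OC)cc(Br)cc1Oc1cc(OC)c(OC)c(OC)c1Oc1cc(OC)c(Oc2cc(OC)c(OC)c(OCC)c2)c(OC)c1 | intermediate
28 | 2,4,6-trimethoxyphenol | COc1cc(OC)c(O)c(OC)c1 | starting material
29 | 4-bromo-2,6-dimethoxybenzaldehyde | O=Cc1c(OC)cc(Br)cc1OC | starting material
30 | 2,6-dimethoxy-4-(2,4,6-trimethoxyphenoxy)benzaldehyde (AB aldehyde) | O=Cc1c(OC)cc(Oc2c(OC)cc(OC)cc2OC)cc1OC | intermediate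
31 | 2,6-dimethoxy-4-(2,4,6-trimethoxyphenoxy)phenyl formate (not isolated) | O=COc1c(OC)cc(Oc2c(OC)cc(OC)cc2OC)cc1OC | intermediate
32 | 2,6-dimethoxy-4-(2,4,6-trimethoxyphenoxy)phenol (AB phenol) | Oc1c(OC)cc(Oc2c(OC)cc(OC)cc2OC)cc1OC | intermediate
33 | 5-bromo-1,2,3-trimethoxybenzene | COc1cc(Br)cc(OC)c1OC | starting material
34 | 1-bromo-2-[chloro(methoxy)methyl]-3,4,5-trimethoxybenzene (not isolated) | COC(Cl)c1c(Br)cc(OC)c(OC)c1OC | intermediate
35 | 6-bromo-2,3,4-trimethoxybenzaldehyde | O=Cc1c(Br)cc(OC)c(OC)c1OC | intermediate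
36 | 6-[2,6-dimethoxy-4-(2,4,6-trimethoxyphenoxy)phenoxy]-2,3,4-trimethoxybenzaldehyde (ABC aldehyde) | O=Cc1c(Oc2c(OC)cc(Oc3c(OC)cc(OC)cc3OC)cc2OC)cc(OC)c(OC)c1OC | intermediate
37 | 6-[2,6-dimethoxy-4-(2,4,6-trimethoxyphenoxy)phenoxy]-2,3,4-trimethoxyphenyl formate (not isolated) | O=COc1c(Oc2c(OC)cc(Oc3c(OC)cc(OC)cc3OC)cc2OC)cc(OC)c(OC)c1OC | intermediate
38 | 6-[2,6-dimethoxy-4-(2,4,6-trimethoxyphenoxy)phenoxy]-2,3,4-trimethoxyphenol (ABC phenol) | Oc1c(Oc2c(OC)cc(Oc3c(OC)cc(OC)cc3OC)cc2OC)cc(OC)c(OC)c1OC | intermediate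
39 | 2-methoxy-4-{6-[2,6-dimethoxy-4-(2,4,6-trimethoxyphenoxy)phenoxy]-2,3,4-trimethoxyphenoxy}-6-{2-[4-(3-ethoxy-4,5-dimethoxyphenoxy)-3,5-dimethoxyphenoxy]-3,4,5-trimethoxyphenoxy}benzaldehyde (protected heptamer aldehyde) | O=Cc1c(OC)cc(Oc2c(Oc3c(OC)cc(Oc4c(OC)cc(OC)cc4OC)cc3OC)cc(OC)c(OC)c2OC)cc1Oc1cc(OC)c(OC)c(OC)c1Oc1cc(OC)c(Oc2cc(OC)c(OC)c(OCC)c2)c(OC)c1 | intermediate
40 | formate ester of 41 on the ring D C4 oxygen (not isolated) | O=COc1c(OC)cc(Oc2c(Oc3c(OC)cc(Oc4c(OC)cc(OC)cc4OC)cc3OC)cc(OC)c(OC)c2OC)cc1Oc1cc(OC)c(OC)c(OC)c1Oc1cc(OC)c(Oc2cc(OC)c(OC)c(OCC)c2)c(OC)c1 | intermediate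
41 | 2-methoxy-4-{6-[2,6-dimethoxy-4-(2,4,6-trimethoxyphenoxy)phenoxy]-2,3,4-trimethoxyphenoxy}-6-{2-[4-(3-ethoxy-4,5-dimethoxyphenoxy)-3,5-dimethoxyphenoxy]-3,4,5-trimethoxyphenoxy}phenol (protected heptamer phenol) | Oc1c(OC)cc(Oc2c(Oc3c(OC)cc(Oc4c(OC)cc(OC)cc4OC)cc3OC)cc(OC)c(OC)c2OC)cc1Oc1cc(OC)c(OC)c(OC)c1Oc1cc(OC)c(Oc2cc(OC)c(OC)c(OCC)c2)c(OC)c1 | intermediate
42 | CNP0130704.0 (heptameric phlorotannin, eighteen free hydroxyls, no stereocentre) | Oc1cc(O)c(Oc2cc(O)c(Oc3cc(O)c(O)c(O)c3Oc3cc(O)c(O)c(Oc4cc(O)c(O)c(O)c4Oc4cc(O)c(Oc5cc(O)c(O)c(O)c5)c(O)c4)c3)c(O)c2)c(O)c1 | target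

Total step count: 19. Longest linear sequence: 13 steps (steps 1, 2, 3, 4, 6, 7, 8, 9, 10, 11, 17, 18, 19); step 5 and steps 12 to 16 are side branches.

Steps most likely to fail

Step 6. The terminal aryl ynol ether may polymerise at the temperature needed to open the vinylogous-ester cyclobutenone. The vinylketene may also dimerise or acylate the product phenol faster than it adds to the alkyne. The fallback builds the same F–G ether by known couplings and sets out from 4 and 26. Sodium ethoxide in ethanol should displace the ortho fluoride of 26 to give 4-bromo-2-ethoxy-6-methoxybenzaldehyde F1. Ullmann coupling of the hindered phenol 4 with F1 (CuI, picolinic acid, K3PO4, DMSO, 90 °C) should give 4-[4-(benzyloxy)-2,6-dimethoxyphenoxy]-2-ethoxy-6-methoxybenzaldehyde F2. Baeyer–Villiger oxidation with mCPBA gives 4-[4-(benzyloxy)-2,6-dimethoxyphenoxy]-2-ethoxy-6-methoxyphenyl formate F3, and methanolysis gives 4-[4-(benzyloxy)-2,6-dimethoxyphenoxy]-2-ethoxy-6-methoxyphenol F4. Methylation with MeI and K2CO3 comes back to the route at 20.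

Step 17. Copper-mediated arylation of the very hindered ring C phenoxide may be slow. Reduction of the bromide of 27, or exchange of the aryloxy group ortho to the formyl group, could then take over. The fallback uses two copper-free substitutions on one ring D building block and sets out from 38 and 25. The phenoxide of 38 and 2,4-difluoro-6-methoxybenzaldehyde (K2CO3, DMF, 60 °C) should react at the para fluorine, which the bulky nucleophile prefers over the fluorine beside the formyl group. This gives 2-fluoro-6-methoxy-4-{6-[2,6-dimethoxy-4-(2,4,6-trimethoxyphenoxy)phenoxy]-2,3,4-trimethoxyphenoxy}benzaldehyde F5. The phenoxide of 25 then displaces the remaining ortho fluoride (Cs2CO3, DMF, 100 °C), which comes back to the route at 39.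

Step 4. The terminal ynol ether may hydrate or oligomerise during aqueous work-up and concentration, so that little intact alkyne reaches step 6. The fallback stores the alkyne in protected form and sets out from 7. The acetylide 9 is made as before and trapped with Me3SiCl at −78 °C to give {[4-(benzyloxy)-2,6-dimethoxyphenoxy]ethynyl}trimethylsilane F6, which should survive chromatography. Brief treatment with K2CO3 in MeOH just before use releases the terminal alkyne, taken on in solution without concentration to dryness, which comes back to the route at 10.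

Further compounds
F1 | step 6 | 4-bromo-2-ethoxy-6-methoxybenzaldehyde | CCOc1cc(Br)cc(OC)c1C=O
F2 | step 6 | 4-[4-(benzyloxy)-2,6-dimethoxyphenoxy]-2-ethoxy-6-methoxybenzaldehyde | O=Cc1c(OCC)cc(Oc2c(OC)cc(OCc3ccccc3)cc2OC)cc1OC
F3 | step 6 | 4-[4-(benzyloxy)-2,6-dimethoxyphenoxy]-2-ethoxy-6-methoxyphenyl formate | O=COc1c(OCC)cc(Oc2c(OC)cc(OCc3ccccc3)cc2OC)cc1OC
F4 | step 6 | 4-[4-(benzyloxy)-2,6-dimethoxyphenoxy]-2-ethoxy-6-methoxyphenol | Oc1c(OCC)cc(Oc2c(OC)cc(OCc3ccccc3)cc2OC)cc1OC
F5 | step 17 | 2-fluoro-6-methoxy-4-{6-[2,6-dimethoxy-4-(2,4,6-trimethoxyphenoxy)phenoxy]-2,3,4-trimethoxyphenoxy}benzaldehyde | O=Cc1c(OC)cc(Oc2c(Oc3c(OC)cc(Oc4c(OC)cc(OC)cc4OC)cc3OC)cc(OC)c(OC)c2OC)cc1F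
F6 | step 4 | {[4-(benzyloxy)-2,6-dimethoxyphenoxy]ethynyl}trimethylsilane | C[Si](C)(C)C#COc1c(OC)cc(OCc2ccccc2)cc1OC
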